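The earlier runs and the new flask are calculated with constants of no real substance; scatter was added.

At the time of reading, 8.0 h, we compare four flasks that differ in temperature and nothing else.

all flasks: substrate 10 mM; catalyst 0.50 mM
- delta: reagent 27 mM; temperature 35 °C; run made earlier
- alpha: reagent 60 mM; temperature 68 °C; run made earlier
- south-west: reagent 40.0 mM; temperature 50 °C; time 8.0 h
- west: reagent 40.0 mM; temperature 20 °C; time 8.0 h
- north-west: reagent 40.0 mM; temperature 65 °C; time 8.0 h
- north-east: reagent 40.0 mM; temperature 80 °C; time 8.0 h

| delta: time / h | delta: target / % | alpha: time / h | alpha: target / % |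
|---|---|---|---|
| 3.00 | 6.3 | 0.250 | 40.0 |
| 6.00 | 5.9 | 0.500 | 39.3 |
| 10.0 | 5.7 | 1.00 | 40.0 |
| 12.0 | 5.4 | 1.50 | 39.0 |
| 15.0 | 6.1 | 3.00 | 40.4 |

(readings scatter by 0.5 percentage points)

- ranking by amount of target, in percent of the substrate charged, from high to low, at 8.0 h (south-west / west / north-west / north-east)
- the amount of target, in percent of the substrate charged of the flask you put first, at 8.0 h
- the amount of target, in percent of the substrate charged of the flask you put last, at 8.0 h

Something looks wrong in these runs. The delta run stands near 5.88 % and the alpha run near 39.7 % from their first readings on. Both have stopped, yet 94.1 % and 60.3 % of the substrate is not target, with reagent still in excess.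

So we follow one substrate molecule at rest. Taking one reagent per substrate, its odds of being target rather than not should be proportional to the free reagent, if this is thermodynamic rather than kinetic control. We call the factor the plateau quotient: target, divided by the substrate not in target and by the reagent not taken by target.

delta: 0.00237 mM⁻¹

alpha: 0.0118 mM⁻¹

chance of target = quotient × reagent / (1 + quotient × reagent)

With the full 40.0 mM, which runs slightly high, delta's quotient gives 8.64 % and alpha's gives 32.0 %. The quotient is larger in the hotter run, so our reckoning puts west, colder than delta, below the first figure. North-east, hotter than alpha, goes above the second, north-west just below it, and south-west between them.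

Ours gives bounds, whereas the forecast gives values with ranges: north-east > north-west > south-west > west, with 41 % (35 % to 47 %) and 3.8 % (2.5 % to 5 %). Its ground: “I read this as equilibrium, and the plateau rises with temperature”.

The flasks give north-east > north-west > south-west > west, with 36.3 % and 1.33 %, so the order held and the top amount lies inside the forecast's range, but the low amount lies below that range, under its 2.5 %, though still within the tolerance of the question.

    target + catalyst ⇌ isomer of the product + catalyst, rate k1*[catalyst]*[target] forward; the back reaction follows from the equilibrium constant (k = 130 M⁻¹ min⁻¹, Ea = 50.0 kJ mol⁻¹)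
    substrate + reagent ⇌ isomer of the product (K = 72.0 M⁻¹, k = 5.50 M⁻¹ min⁻¹, Ea = 53.0 kJ mol⁻¹, ΔH = −90.0 kJ mol⁻¹)
    substrate + reagent ⇌ target (K = 23.0 M⁻¹, k = 30.0 M⁻¹ min⁻¹, Ea = 45.0 kJ mol⁻¹, ΔH = −7.00 kJ mol⁻¹)
    (constants at 50 °C)

The quotient counts the isomer of the product as unreacted substrate: at 8.00 h the west flask holds 97.2 % of it, and its quotient is 3.38 × 10⁻⁴ mM⁻¹, lower than delta's. Run at −5 °C, the same flask holds 19.4 % target at 8.00 h, a quotient of 0.00633 mM⁻¹, higher than delta's though colder. West itself fell from 2.13 % at 4.00 h to 1.33 % at 8.00 h. Left until 80.0 h, west stays at 1.32 % and north-east at 36.3 %.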